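A direct plan would lithiate the dihydrofuran A1, add it to the cyclobutenedione A2, expand the four-membered ring by an acid-triggered acyl shift to the spiro-enedione A3, and finish by adding the acetyl anion equivalent A4 and hydrolysing. Its weakest steps would be:
- the addition/ring expansion, which would have no direct precedent, since acid would have to favour acyl over vinyl migration rather than simply hydrolyse the enol ether;
- the last carbonyl addition, which would face two nearly equivalent carbonyl groups and two faces, so C5 and C9 would be set with little control and double addition would threaten;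
- the operations that only prepare A1 and A2, which would add length without complexity.

The strategy exploits the tertiary α-ketol at C9 of the cyclopentenone ring (hydroxyl and acetyl next to spiro C5): its 1,2-shift isomer is a six-membered ketol 10, in which the acetyl carbon is still a ring member and all ring carbons map onto a phenol. 10 would arise by oxidative dearomatisation, the side-chain tertiary hydroxyl closing the oxolane at the chain-bearing ortho carbon, then ketohydroxylation. In the key step an aluminium-chelated shift of the C5–C10 ring bond would expel one ring carbon as the acetyl group, form the five-membered ring and set C9 from C5. No carbanion is added to a dione, and no strained ring or enol ether is needed.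

Key step: step 7

Remark: the SMILES fixes C2 as S, opposite to C2 of natural (2R,4′R,8′R)-α-tocopherol under the same priority order, so this centre would be made from natural phytol by reagent control; locants of the spiro compounds follow 1-oxaspiro nomenclature (O1, C2, spiro C5).

Step 1
Reactants: 1 natural phytol [(2E,7R,11R)-3,7,11,15-tetramethylhexadec-2-en-1-ol]
Product: 2 (2S,3S)-2,3-epoxyphytol {[(2S,3S)-3-methyl-3-[(4R,8R)-4,8,12-trimethyltridecyl]oxiran-2-yl]methanol}
Conditions: Ti(OiPr)4 (10 mol %), L-(+)-diethyl tartrate (12 mol %), t-BuOOH (2 equiv, decane), 4 Å molecular sieves, CH2Cl2, −20 °C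
Reagents that add atoms: tert-butyl hydroperoxide, CC(C)(C)OO
Why: Sharpless asymmetric epoxidation of an (E)-trisubstituted allylic alcohol, in which L-(+)-tartrate directs oxygen to the face that gives the (2S,3S)-epoxide, so the tertiary C–O centre that becomes C2 of the target is set under reagent control.

Step 2
Reactants: 2 (2S,3S)-2,3-epoxyphytol
Product: 4 (S)-isophytol [(3S,7R,11R)-3,7,11,15-tetramethylhexadec-1-en-3-ol], via epoxy iodide 3 (not isolated)
Conditions: PPh3, I2, imidazole, THF, 0 °C; then Zn dust, AcOH, 0 °C → rt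
Reagents that add atoms: none
Why: Appel-type iodination of the primary alcohol and zinc-induced reductive β-elimination of the resulting 2,3-epoxy iodide move the hydroxyl to C3 without breaking the C3–O bond, so the tertiary carbinol keeps its configuration (3S).

Step 3
Reactants: 5 2,3,5-trimethylphenol
Product: 6 2-bromo-3,5,6-trimethylphenol
Conditions: NBS (1.0 equiv), i-Pr2NH (10 mol %), CH2Cl2, 0 °C
Reagents that add atoms: N-bromosuccinimide, O=C1CCC(=O)N1Br
Why: Amine-mediated ortho-selective electrophilic bromination of a phenol with N-bromosuccinimide, which should deliver bromine to the only free ortho position (the para position is flanked by two methyl groups); no stereocentre is involved.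

Step 4
Reactants: 4 (S)-isophytol; 6 2-bromo-3,5,6-trimethylphenol
Product: 8 2-[(3S,7R,11R)-3-hydroxy-3,7,11,15-tetramethylhexadecyl]-3,5,6-trimethylphenol, via B-alkyl-9-BBN adduct 7 (not isolated)
Conditions: 9-BBN (2.2 equiv), THF, 0 °C → rt; then 6, Pd(OAc)2 (5 mol %), SPhos (10 mol %), aq. K3PO4 (4 equiv), THF, 65 °C
Reagents that add atoms: none
Why: Anti-Markovnikov hydroboration of the vinyl group with 9-BBN (a second equivalent is taken up by the hydroxyl) followed by B-alkyl Suzuki–Miyaura coupling with the hindered aryl bromide under a bulky biarylphosphine ligand joins C1 of the chain to the arene without touching any stereocentre.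

Step 5
Reactants: 8 2-[(3S,7R,11R)-3-hydroxy-3,7,11,15-tetramethylhexadecyl]-3,5,6-trimethylphenol
Product: 9 (2S,5R)-2,7,8,10-tetramethyl-2-[(4R,8R)-4,8,12-trimethyltridecyl]-1-oxaspiro[4.5]deca-7,9-dien-6-one
Conditions: PhI(OAc)2 (1.1 equiv), (CF3)2CHOH, 0 °C; preparative HPLC (silica) to remove the C5 epimer
Reagents that add atoms: none
Why: Oxidative dearomatisation of the phenol by the trivalent iodine reagent with ortho-spirocyclisation, the tethered tertiary hydroxyl attacking the chain-bearing ortho carbon in a 5-exo mode (it cannot reach the para carbon), should give the 6,6-disubstituted cyclohexa-2,4-dienone; the remote C2 centre cannot bias the new spiro centre C5, so both epimers are expected in similar amounts and the (5R)-epimer would be isolated by chromatography.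

Step 6
Reactants: 9 (2S,5R)-2,7,8,10-tetramethyl-2-[(4R,8R)-4,8,12-trimethyltridecyl]-1-oxaspiro[4.5]deca-7,9-dien-6-one
Product: 10 (2S,5R,10R)-10-hydroxy-2,7,8,10-tetramethyl-2-[(4R,8R)-4,8,12-trimethyltridecyl]-1-oxaspiro[4.5]dec-7-ene-6,9-dione
Conditions: RuCl3·xH2O (2 mol %), KHSO5 (as 2KHSO5·KHSO4·K2SO4, 2.5 equiv), NaHCO3, EtOAc/MeCN/H2O, rt, short contact time
Reagents that add atoms: potassium peroxymonosulfate, [K+].[O-]S(=O)(=O)OO
Why: Ruthenium tetroxide-catalysed ketohydroxylation ([3+2] addition, then oxidation of the secondary ruthenate) should single out the trisubstituted γ,δ-alkene, the more electron-rich of the two, with the tertiary carbon ending as the carbinol and the CH carbon as the ketone, and addition anti to the allylic ring oxygen, as in osmylations of allylic ethers, would set C10 as R (hydroxyl trans to O1); the oxolane has no C–H next to oxygen that could be attacked.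

Step 7
Reactants: 10 (2S,5R,10R)-10-hydroxy-2,7,8,10-tetramethyl-2-[(4R,8R)-4,8,12-trimethyltridecyl]-1-oxaspiro[4.5]dec-7-ene-6,9-dione
Product: 11 alpha-tocospiro A [(2S,5R,9S)-9-acetyl-9-hydroxy-2,7,8-trimethyl-2-[(4R,8R)-4,8,12-trimethyltridecyl]-1-oxaspiro[4.4]non-7-en-6-one]
Conditions: Al(O-t-Bu)3 (1.5 equiv), toluene, 60 °C; then aq. potassium sodium tartrate
Reagents that add atoms: none
Why: Ligand exchange would give the aluminium alkoxide of the C10 carbinol chelated to the C9 carbonyl, and in this five-membered chelate the C5–C10 ring bond lies over the carbonyl π* orbital, so C5 migrates suprafacially from C10 to C9 with retention, C10 becoming the acetyl carbonyl and C9 the new aluminium-bound carbinol. The closest known reaction type is the α-ketol (acyloin) rearrangement in its chelate-controlled aluminium alkoxide form, and, in this ring-contracting direction, the isomerisation of hop α-acids (6-hydroxycyclohexa-2,4-dienones) to iso-α-acids (4-acyl-4-hydroxycyclopent-2-enones). The cyclopentenone ring is closed by this 1,2-shift of a ring bond, a contraction from six to five members and not an end-on cyclisation. C9 is the only new stereocentre and is controlled by C5 through the chelate: with the two oxygens syn and the C10 hydroxyl trans to O1, the half-chair that places O1 pseudo-equatorial and C4 pseudo-axial delivers C5 to the carbonyl face that leaves acetyl cis and hydroxyl trans to O1, that is 9S. The step needs migration of the ring carbon rather than of the methyl group and an equilibrium on the side of the five-membered ring: the first should be secured by the C6 carbonyl on C5, which stabilises the enolate-like character of the migrating carbon, the second by the product acetyl carbinol being the better chelating ligand for aluminium and by relief of the doubly acceptor-substituted enedione.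

**Compound list**
1 | natural phytol, (2E,7R,11R)-3,7,11,15-tetramethylhexadec-2-en-1-ol | OC/C=C(\C)CCC[C@H](C)CCC[C@H](C)CCCC(C)C | starting material
2 | (2S,3S)-2,3-epoxyphytol, [(2S,3S)-3-methyl-3-[(4R,8R)-4,8,12-trimethyltridecyl]oxiran-2-yl]methanol | OC[C@@H]1O[C@@]1(C)CCC[C@H](C)CCC[C@H](C)CCCC(C)C | intermediate
3 | epoxy iodide, (2R,3S)-2-(iodomethyl)-3-methyl-3-[(4R,8R)-4,8,12-trimethyltridecyl]oxirane | IC[C@@H]1O[C@@]1(C)CCC[C@H](C)CCC[C@H](C)CCCC(C)C | intermediate
4 | (S)-isophytol, (3S,7R,11R)-3,7,11,15-tetramethylhexadec-1-en-3-ol | C=C[C@](O)(C)CCC[C@H](C)CCC[C@H](C)CCCC(C)C | intermediate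
5 | 2,3,5-trimethylphenol | Cc1cc(C)c(C)c(O)c1 | starting material
6 | 2-bromo-3,5,6-trimethylphenol | Cc1cc(C)c(C)c(O)c1Br | intermediate
7 | B-alkyl-9-BBN adduct, 9-[(3R,7R,11R)-3-(9-borabicyclo[3.3.1]nonan-9-yloxy)-3,7,11,15-tetramethylhexadecyl]-9-borabicyclo[3.3.1]nonane (3R only through the change in priorities) | B1(CC[C@@](C)(OB2C3CCCC2CCC3)CCC[C@H](C)CCC[C@H](C)CCCC(C)C)C2CCCC1CCC2 | intermediate
8 | 2-[(3S,7R,11R)-3-hydroxy-3,7,11,15-tetramethylhexadecyl]-3,5,6-trimethylphenol | Cc1cc(C)c(CC[C@@](C)(O)CCC[C@H](C)CCC[C@H](C)CCCC(C)C)c(O)c1C | intermediate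
9 | (2S,5R)-2,7,8,10-tetramethyl-2-[(4R,8R)-4,8,12-trimethyltridecyl]-1-oxaspiro[4.5]deca-7,9-dien-6-one | O=C1C(C)=C(C)C=C(C)[C@]12CC[C@](C)(CCC[C@H](C)CCC[C@H](C)CCCC(C)C)O2 | intermediate
10 | (2S,5R,10R)-10-hydroxy-2,7,8,10-tetramethyl-2-[(4R,8R)-4,8,12-trimethyltridecyl]-1-oxaspiro[4.5]dec-7-ene-6,9-dione | O=C1C(C)=C(C)C(=O)[C@](C)(O)[C@]12CC[C@](C)(CCC[C@H](C)CCC[C@H](C)CCCC(C)C)O2 | intermediate
11 | alpha-tocospiro A, (2S,5R,9S)-9-acetyl-9-hydroxy-2,7,8-trimethyl-2-[(4R,8R)-4,8,12-trimethyltridecyl]-1-oxaspiro[4.4]non-7-en-6-one | CC(=O)[C@]1(O)C(C)=C(C)C(=O)[C@@]12CC[C@](C)(CCC[C@H](C)CCC[C@H](C)CCCC(C)C)O2 | target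

Total steps: 7. Longest linear sequence: 6 steps (1, 2, 4, 5, 6, 7, from phytol).

**Steps most likely to fail**

Step 7. The 1,2-shift may stall at the six-membered ketol (unfavourable equilibrium or slow migration), run through a non-chelated transition state that gives the C9 epimer, or move the methyl group instead of the ring carbon. Fallback: give up the concerted shift and cleave and re-form the ring. From 10, K2CO3 in MeOH at rt would open the β-hydroxy ketone by retro-aldol cleavage of C5–C10 to the enolate of (2Z)-2,3-dimethyl-1-[(5S)-5-methyl-5-[(4R,8R)-4,8,12-trimethyltridecyl]oxolan-2-yl]hex-2-ene-1,4,5-trione F1. Its 5-(enolexo)-exo-trig aldol closure onto the inner carbonyl of the 1,2-dione would lead to 11. This closure is reversible and should settle on the less crowded arrangement (acetyl cis to O1), but it scrambles C5, so 11 would have to be separated from its C5,C9-bis-epimer at the end.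

Step 5. The dearomatisation may be diverted by attack of solvent or acetate at the free para position with over-oxidation to the quinone, by loss of a benzylic proton to a quinone methide, or by acid-induced dienone–phenol rearrangement, and it gives no control at C5. Fallback: oxygenate the ring first and close the oxolane by epoxide opening.
- From 4, hydroboration (via 7) and coupling as in step 4, but with 1-bromo-2,5-dimethoxy-3,4,6-trimethylbenzene F2, would give (3S,7R,11R)-1-(2,5-dimethoxy-3,4,6-trimethylphenyl)-3,7,11,15-tetramethylhexadecan-3-ol F3.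
- (NH4)2Ce(NO3)6 in MeCN/H2O would unmask 2-[(3S,7R,11R)-3-hydroxy-3,7,11,15-tetramethylhexadecyl]-3,5,6-trimethylcyclohexa-2,5-diene-1,4-dione F4.
- H2O2/Na2CO3 in EtOH would epoxidise either ring double bond from either face without selectivity, so (1S,6R)-1-[(3S,7R,11R)-3-hydroxy-3,7,11,15-tetramethylhexadecyl]-3,4,6-trimethyl-7-oxabicyclo[4.1.0]hept-3-ene-2,5-dione F5 would have to be separated from its isomers.
- BF3·OEt2 in CH2Cl2 at low temperature would let the tertiary hydroxyl open the epoxide at the chain-bearing carbon (5-exo, inversion), which gives 10 directly with the hydroxyl trans to O1.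

Step 6. Ruthenium tetroxide may cleave the alkene or the new ketol, attack the enone double bond or tertiary C–H bonds of the chain, or add from the O1 face and give the C10 epimer. Fallback: separate the two oxidation events. From 9, OsO4 (cat.) and N-methylmorpholine N-oxide in acetone/H2O would give the cis-diol (2S,5R,9S,10S)-9,10-dihydroxy-2,7,8,10-tetramethyl-2-[(4R,8R)-4,8,12-trimethyltridecyl]-1-oxaspiro[4.5]dec-7-en-6-one F6, whose configuration can be checked before going on. Oxidation of the secondary allylic alcohol alone (TEMPO with PhI(OAc)2, or Dess–Martin periodinane) would then give 10.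

**Further compounds**
F1 | step 7 | (2Z)-2,3-dimethyl-1-[(5S)-5-methyl-5-[(4R,8R)-4,8,12-trimethyltridecyl]oxolan-2-yl]hex-2-ene-1,4,5-trione (formed as its enolate; C2 of the oxolane not defined) | CC(=O)C(=O)/C(C)=C(C)\C(=O)C1CC[C@](C)(CCC[C@H](C)CCC[C@H](C)CCCC(C)C)O1
F2 | step 5 | 1-bromo-2,5-dimethoxy-3,4,6-trimethylbenzene | COc1c(C)c(C)c(OC)c(C)c1Br
F3 | step 5 | (3S,7R,11R)-1-(2,5-dimethoxy-3,4,6-trimethylphenyl)-3,7,11,15-tetramethylhexadecan-3-ol | COc1c(C)c(C)c(OC)c(C)c1CC[C@@](C)(O)CCC[C@H](C)CCC[C@H](C)CCCC(C)C
F4 | step 5 | 2-[(3S,7R,11R)-3-hydroxy-3,7,11,15-tetramethylhexadecyl]-3,5,6-trimethylcyclohexa-2,5-diene-1,4-dione | CC1=C(C)C(=O)C(CC[C@@](C)(O)CCC[C@H](C)CCC[C@H](C)CCCC(C)C)=C(C)C1=O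
F5 | step 5 | (1S,6R)-1-[(3S,7R,11R)-3-hydroxy-3,7,11,15-tetramethylhexadecyl]-3,4,6-trimethyl-7-oxabicyclo[4.1.0]hept-3-ene-2,5-dione | O=C1C(C)=C(C)C(=O)[C@]2(C)O[C@]12CC[C@@](C)(O)CCC[C@H](C)CCC[C@H](C)CCCC(C)C
F6 | step 6 | (2S,5R,9S,10S)-9,10-dihydroxy-2,7,8,10-tetramethyl-2-[(4R,8R)-4,8,12-trimethyltridecyl]-1-oxaspiro[4.5]dec-7-en-6-one | O=C1C(C)=C(C)[C@H](O)[C@](C)(O)[C@]12CC[C@](C)(CCC[C@H](C)CCC[C@H](C)CCCC(C)C)O2
A1 | direct plan | (2S)-2-methyl-2-[(4R,8R)-4,8,12-trimethyltridecyl]-2,3-dihydrofuran | C1=CC[C@](C)(CCC[C@H](C)CCC[C@H](C)CCCC(C)C)O1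
A2 | direct plan | 3,4-dimethylcyclobut-3-ene-1,2-dione | CC1=C(C)C(=O)C1=O
A3 | direct plan | (2S)-2,7,8-trimethyl-2-[(4R,8R)-4,8,12-trimethyltridecyl]-1-oxaspiro[4.4]non-7-ene-6,9-dione | CC1=C(C)C(=O)C2(CC[C@](C)(CCC[C@H](C)CCC[C@H](C)CCCC(C)C)O2)C1=O
A4 | direct plan | 1-ethoxyvinyllithium | [Li]C(=C)OCC
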